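**Strategy.** The upper pyran ring (ring C: O1–C2–C3–C4–C4a–C8a) is cut at C2–C3 and C4–C4a. This gives an aryl oxocarbenium ion (ring A–O1=C2H–ring B, from an O-aryl O-methyl acetal) and an E enol acetate on C6 of ring D of benzylated, C8-brominated (+)-gallocatechin, so the 4→6 link is set beforehand. A chiral-acid-controlled cationic [4+2] annulation (oxa-Povarov) then forms both C–C bonds, ring C and the C2/C3/C4 triad in one operation. It exploits the phloroglucinol-type ring D, which makes C3 the nucleophilic alkene carbon and stabilises charge at C4, and the resorcinol-type ring A, which closes at C4a para to its C7 oxygen.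

Key step: step 10

Remarks on the chemistry:
- Flavan numbering is used for each unit. The upper (fisetinidol) unit has rings A (benzo), B (catechol) and C (pyran). The lower (gallocatechin) unit has rings D (benzo), E (pyrogallol) and F (pyran). Bn = benzyl, Bpin = 4,4,5,5-tetramethyl-1,3,2-dioxaborolan-2-yl.
- Assumption: (+)-gallocatechin (2R,3S) is taken as a commercial starting material.
- Assumption: the enantiomeric series of the acid catalyst in step 10 cannot be predicted with certainty. The route is written for the form that a trial run identifies as the one that delivers the 2R,3S,4S adduct.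

**Step 1**
Reactants: 1 (+)-gallocatechin
Product: 2 5,7,3',4',5'-penta-O-benzyl-(+)-gallocatechin
Conditions: BnBr (5.5 equiv), K2CO3, DMF, 0 °C to rt, argon
Reagents that add atoms: benzyl bromide, BrCc1ccccc1
Why: Williamson etherification with a carbonate base should benzylate the five phenols only, since the secondary 3-OH is not deprotonated and the mild base leaves C2 and C3 untouched.

**Step 2**
Reactants: 2 5,7,3',4',5'-penta-O-benzyl-(+)-gallocatechin
Product: 3 3,5,7,3',4',5'-hexa-O-benzyl-(+)-gallocatechin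
Conditions: NaH, BnBr, cat. Bu4NI, THF/DMF, 0 °C to rt
Reagents that add atoms: benzyl bromide, BrCc1ccccc1
Why: Williamson etherification of the alkoxide caps the 3-OH so that no free hydroxyl meets the Vilsmeier salt, the lithium base or the oxocarbenium ion later, and no stereocenter is touched.

**Step 3**
Reactants: 3 hexa-O-benzyl-(+)-gallocatechin
Product: 4 8-bromo-hexa-O-benzyl-(+)-gallocatechin
Conditions: NBS (1.0 equiv), CH2Cl2, −78 to 0 °C
Reagents that add atoms: N-bromosuccinimide, O=C1CCC(=O)N1Br
Why: Electrophilic aromatic bromination of the phloroglucinol-type ring D of 5,7-di-O-benzylflavans should go to C8, the less hindered of its two free positions, which blocks C8 and leaves C6 as the only nucleophilic site of that ring.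

**Step 4**
Reactants: 4 8-bromo-hexa-O-benzyl-(+)-gallocatechin
Product: 6 8-bromo-hexa-O-benzyl-(+)-gallocatechin-6-carbaldehyde, via iminium chloride 5 (not isolated)
Conditions: (chloromethylene)dimethyliminium chloride, DMF/MeCN, 0 to 50 °C; then aq. NaOAc
Reagents that add atoms: (chloromethylene)dimethyliminium chloride, C[N+](C)=CCl.[Cl-]; water, O
Why: Vilsmeier–Haack formylation should attack the only free position of the trioxygenated ring D (C6, ortho to both benzyloxy groups and para to O1) in preference to the less activated ring E, and hydrolysis of iminium salt 5 gives the aldehyde.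

**Step 5**
Reactants: 6 8-bromo-hexa-O-benzyl-(+)-gallocatechin-6-carbaldehyde
Product: 7 E alkenyl pinacol boronate (ring D C6–CH=CH–Bpin)
Conditions: CH2(Bpin)2, lithium 2,2,6,6-tetramethylpiperidide, THF, 0 °C; then 6, −78 °C to rt
Reagents that add atoms: bis(pinacolato)borylmethane, CC1(C)OB(CB2OC(C)(C)C(C)(C)O2)OC1(C)C
Why: Boron–Wittig olefination (addition of the lithiated gem-diboronate to the aldehyde and syn elimination of the boron alkoxide) should give the E alkenyl boronate, because the aryl group and the remaining boryl group sit anti in the elimination.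

**Step 6**
Reactants: 7 E alkenyl pinacol boronate
Product: 8 potassium E alkenyltrifluoroborate
Conditions: KHF2 (aq.), MeOH/THF, rt
Reagents that add atoms: potassium hydrogen difluoride, F.[F-].[K+]
Why: Fluoride exchange at boron should convert the pinacol ester into the trifluoroborate with retention of the E geometry, giving the boron partner needed for the copper-catalysed acyloxylation.

**Step 7**
Reactants: 8 potassium E alkenyltrifluoroborate
Product: 9 E enol acetate (ring D C6–CH=CH–OAc)
Conditions: AcOH (2 equiv), CuBr (10 mol %), DMAP (20 mol %), 4 Å MS, O2 (1 atm), MeCN, 40 °C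
Reagents that add atoms: acetic acid, CC(=O)O
Why: Chan–Lam-type oxidative C–O coupling of alkenyltrifluoroborates with carboxylic acids is stereoretentive, so the E enol acetate should result, and the aryl bromide is inert to copper at this temperature.

**Step 8**
Reactants: 10 3,4-bis(benzyloxy)benzaldehyde
Product: 11 3,4-bis(benzyloxy)benzaldehyde dimethyl acetal
Conditions: HC(OMe)3, MeOH, cat. p-TsOH, rt; then Et3N
Reagents that add atoms: trimethyl orthoformate, COC(OC)OC; methanol, CO
Why: Acid-catalysed acetalisation, driven by the orthoformate as water scavenger, should convert the aldehyde into its dimethyl acetal.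

**Step 9**
Reactants: 11 3,4-bis(benzyloxy)benzaldehyde dimethyl acetal; 12 3-(benzyloxy)phenol
Product: 14 racemic O-[3-(benzyloxy)phenyl] O-methyl acetal of 3,4-bis(benzyloxy)benzaldehyde, via chloro ether 13 (not isolated)
Conditions: AcCl (1.1 equiv), cat. SOCl2, CH2Cl2, 0 °C to rt, evaporate; then 12, NaH, THF, 0 °C
Reagents that add atoms: none
Why: Acetyl chloride should exchange one methoxy group of the acetal for chloride to give α-chloro ether 13, and SN1-type O-alkylation of the sodium phenoxide of 12 by it gives the mixed acetal, whose stereocenter is erased on ionisation in step 10.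

**Step 10**
Reactants: 14 racemic O-aryl O-methyl acetal; 9 E enol acetate
Product: 17 3-O-acetyl protected bromo dimer (upper unit 2R,3S,4S; lower unit 2R,3S), via oxocarbenium ion 15 (not isolated), via benzylic cation 16 (not isolated)
Conditions: IDPi acid HN[P(=NSO2CF3)(O2C20H10Ar2)]2 with Ar = 3,5-(CF3)2C6H3 (from enantiopure 3,3'-Ar2-BINOL; 5 mol %; the antipode that gives the 2R,3S,4S adduct), 5 Å MS, CHCl3/toluene, −40 °C, slow addition of 14 (1.3 equiv) to 9
Reagents that add atoms: none
Why: Proposed new method: the acid ionises acetal 14 (methanol is taken up by the sieves) to the E aryl oxocarbenium ion 15, paired with the confined chiral anion; C3 of 9 adds to C2 to give the C4 cation 16 (stabilised by the three oxygens of ring D and bridged by the neighbouring acetoxy group), which is captured by C4a of ring A with loss of the proton that turns the acid over. The closest known reaction is the SnCl4-promoted oxa-Povarov annulation of O-aryl O-alkyl acetals with styrenes to 2,4-cis chromans, and the closest asymmetric relatives are chiral-phosphate-controlled Povarov reactions and confined-acid-catalysed additions to oxocarbenium ions; new here is counter-anion control of the oxygen series. Ring C closes as a formal inverse-demand [4+2] between the 2-oxadiene cation C4a=C8a–O1=C2 and the C3=C4 alkene, the last event being a 6-endo-trig Friedel–Crafts alkylation. C2 and C3 are set together in the first bond formation, the anion choosing the face of 15 (absolute sense, 2R) and the endo position of ring D placing the acetoxy group exo (2,3-trans); C4 is set in the closure, trans to the acetoxy group through the E alkene geometry, acetoxonium participation and an all-equatorial chair. The step needs bonding through C3 and not C4, which the weakly donating enol ester oxygen leaves to the strongly donating ring D, closure para to the C7 benzyloxy group of ring A, which is the unhindered ortho position, and no arylation of ring D, which the C8 bromine prevents. The lower-unit stereocenters are too remote to steer, so a wrong-face adduct would be a diastereomer of 17 and should be removable by chromatography.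

**Step 11**
Reactants: 17 3-O-acetyl protected dimer
Product: 18 protected bromo dimer
Conditions: K2CO3 (cat.), MeOH/THF, rt
Reagents that add atoms: none
Why: Base-catalysed transesterification (methanolysis) should remove the 3-acetate without touching benzyl ethers, the aryl bromide or any stereocenter, and it is placed before the phenols are freed so that no polyphenol meets base.

**Step 12**
Reactants: 18 protected bromo dimer
Product: 19 target
Conditions: H2 (1 atm), Pd(OH)2/C, Et3N (1.5 equiv), THF/MeOH/H2O, rt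
Reagents that add atoms: none
Why: Catalytic hydrogenolysis should cleave the nine benzyl ethers and the C8–Br bond in one operation, the amine buffering the HBr so that the acid-labile interflavan bond and the two C2 ether stereocenters survive.

**Compound list**

1 | (+)-gallocatechin, (2R,3S)-2-(3,4,5-trihydroxyphenyl)chromane-3,5,7-triol | Oc1cc(O)c2c(c1)O[C@H](c1cc(O)c(O)c(O)c1)[C@@H](O)C2 | starting material
2 | (2R,3S)-5,7-bis(benzyloxy)-2-[3,4,5-tris(benzyloxy)phenyl]chroman-3-ol | c1ccccc1COc1cc(OCc2ccccc2)c2c(c1)O[C@H](c1cc(OCc3ccccc3)c(OCc3ccccc3)c(OCc3ccccc3)c1)[C@@H](O)C2 | intermediate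
3 | (2R,3S)-3,5,7-tris(benzyloxy)-2-[3,4,5-tris(benzyloxy)phenyl]chromane | c1ccccc1COc1cc(OCc2ccccc2)c2c(c1)O[C@H](c1cc(OCc3ccccc3)c(OCc3ccccc3)c(OCc3ccccc3)c1)[C@@H](OCc1ccccc1)C2 | intermediate
4 | (2R,3S)-3,5,7-tris(benzyloxy)-8-bromo-2-[3,4,5-tris(benzyloxy)phenyl]chromane | c1ccccc1COc1cc(OCc2ccccc2)c2c(c1Br)O[C@H](c1cc(OCc3ccccc3)c(OCc3ccccc3)c(OCc3ccccc3)c1)[C@@H](OCc1ccccc1)C2 | intermediate
5 | N,N-dimethyliminium chloride of aldehyde 6 (ring D C6–CH=NMe2+ Cl−) | c1ccccc1COc1c(C=[N+](C)C)c(OCc2ccccc2)c2c(c1Br)O[C@H](c1cc(OCc3ccccc3)c(OCc3ccccc3)c(OCc3ccccc3)c1)[C@@H](OCc1ccccc1)C2.[Cl-] | intermediate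
6 | (2R,3S)-3,5,7-tris(benzyloxy)-8-bromo-2-[3,4,5-tris(benzyloxy)phenyl]chromane-6-carbaldehyde | c1ccccc1COc1c(C=O)c(OCc2ccccc2)c2c(c1Br)O[C@H](c1cc(OCc3ccccc3)c(OCc3ccccc3)c(OCc3ccccc3)c1)[C@@H](OCc1ccccc1)C2 | intermediate
7 | 2-{(E)-2-[(2R,3S)-3,5,7-tris(benzyloxy)-8-bromo-2-(3,4,5-tris(benzyloxy)phenyl)chroman-6-yl]vinyl}-4,4,5,5-tetramethyl-1,3,2-dioxaborolane | c1ccccc1COc1c(/C=C/B2OC(C)(C)C(C)(C)O2)c(OCc2ccccc2)c2c(c1Br)O[C@H](c1cc(OCc3ccccc3)c(OCc3ccccc3)c(OCc3ccccc3)c1)[C@@H](OCc1ccccc1)C2 | intermediate
8 | potassium (E)-trifluoro{2-[(2R,3S)-3,5,7-tris(benzyloxy)-8-bromo-2-(3,4,5-tris(benzyloxy)phenyl)chroman-6-yl]vinyl}borate | c1ccccc1COc1c(/C=C/[B-](F)(F)F)c(OCc2ccccc2)c2c(c1Br)O[C@H](c1cc(OCc3ccccc3)c(OCc3ccccc3)c(OCc3ccccc3)c1)[C@@H](OCc1ccccc1)C2.[K+] | intermediate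
9 | (E)-2-[(2R,3S)-3,5,7-tris(benzyloxy)-8-bromo-2-(3,4,5-tris(benzyloxy)phenyl)chroman-6-yl]vinyl acetate | c1ccccc1COc1c(/C=C/OC(C)=O)c(OCc2ccccc2)c2c(c1Br)O[C@H](c1cc(OCc3ccccc3)c(OCc3ccccc3)c(OCc3ccccc3)c1)[C@@H](OCc1ccccc1)C2 | intermediate
10 | 3,4-bis(benzyloxy)benzaldehyde | O=Cc1ccc(OCc2ccccc2)c(OCc2ccccc2)c1 | starting material
11 | 1,2-bis(benzyloxy)-4-(dimethoxymethyl)benzene | COC(OC)c1ccc(OCc2ccccc2)c(OCc2ccccc2)c1 | intermediate
12 | 3-(benzyloxy)phenol | Oc1cccc(OCc2ccccc2)c1 | starting material
13 | 1,2-bis(benzyloxy)-4-[chloro(methoxy)methyl]benzene (racemic) | COC(Cl)c1ccc(OCc2ccccc2)c(OCc2ccccc2)c1 | intermediate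
14 | 1,2-bis(benzyloxy)-4-{[3-(benzyloxy)phenoxy](methoxy)methyl}benzene (racemic) | COC(Oc1cccc(OCc2ccccc2)c1)c1ccc(OCc2ccccc2)c(OCc2ccccc2)c1 | intermediate
15 | (E)-[3-(benzyloxy)phenyl][3,4-bis(benzyloxy)benzylidene]oxonium ion (paired with the catalyst anion) | c1ccccc1COc1cccc(/[O+]=C/c2ccc(OCc3ccccc3)c(OCc3ccccc3)c2)c1 | intermediate
16 | open-chain C4 benzylic cation, ring A–O1–C2H(ring B)–C3H(OAc)–C4H(+)–ring D, configured at C2 and C3 as in 17 | c1ccccc1COc1cccc(O[C@H](c2ccc(OCc3ccccc3)c(OCc3ccccc3)c2)[C@@H](OC(C)=O)[CH+]c2c(OCc3ccccc3)c(Br)c3c(c2OCc2ccccc2)C[C@H](OCc2ccccc2)[C@@H](c2cc(OCc4ccccc4)c(OCc4ccccc4)c(OCc4ccccc4)c2)O3)c1 | intermediate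
17 | upper-unit 3-O-acetyl-7,3',4'-tri-O-benzyl, lower-unit 8-bromo-3,5,7,3',4',5'-hexa-O-benzyl derivative of the target; upper unit 2R,3S,4S, lower unit 2R,3S | c1ccccc1COc1ccc2c(c1)O[C@H](c1ccc(OCc3ccccc3)c(OCc3ccccc3)c1)[C@@H](OC(C)=O)[C@@H]2c1c(OCc2ccccc2)c(Br)c2c(c1OCc1ccccc1)C[C@H](OCc1ccccc1)[C@@H](c1cc(OCc3ccccc3)c(OCc3ccccc3)c(OCc3ccccc3)c1)O2 | intermediate
18 | upper-unit 7,3',4'-tri-O-benzyl, lower-unit 8-bromo-3,5,7,3',4',5'-hexa-O-benzyl derivative of the target (upper 3-OH free); upper unit 2R,3S,4S, lower unit 2R,3S | c1ccccc1COc1ccc2c(c1)O[C@H](c1ccc(OCc3ccccc3)c(OCc3ccccc3)c1)[C@@H](O)[C@@H]2c1c(OCc2ccccc2)c(Br)c2c(c1OCc1ccccc1)C[C@H](OCc1ccccc1)[C@@H](c1cc(OCc3ccccc3)c(OCc3ccccc3)c(OCc3ccccc3)c1)O2 | intermediate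
19 | target; upper unit 2R,3S,4S, lower unit 2R,3S | Oc1ccc2c(c1)O[C@H](c1ccc(O)c(O)c1)[C@@H](O)[C@@H]2c1c(O)cc2c(c1O)C[C@H](O)[C@@H](c1cc(O)c(O)c(O)c1)O2 | target

**Step count.** Total: 12 steps. Longest linear sequence: 10 steps (steps 1–7, 10, 11, 12); steps 8 and 9 form the short branch.

**Steps most likely to fail**

1. Step 10. The ion pair may discriminate the two faces of the oxocarbenium ion poorly, bonding may occur through the wrong alkene carbon, or the acid may cause self-condensation of the electron-rich enol acetate before the acetal ionises. The fallback uses known chemistry, sets out from 4 and comes back at 18. Commercial (2R,3R)-fustin is benzylated at its three phenols (BnBr, K2CO3, DMF) to 7,3',4'-tri-O-benzylfustin F1. Reduction with NaBH4 (THF/EtOH, 0 °C) should give the 2,3-trans-3,4-trans flavan-3,4-diol F2. F2 is then ionised at C4 (BF3·OEt2, CH2Cl2, −20 °C) in the presence of 4. Friedel–Crafts capture of the C4 benzylic cation at C6 of ring D (C8 is blocked by bromine), from the face anti to the 3-hydroxyl, should give 18 directly. The C2/C3 configuration of the upper unit then comes from the chiral pool.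

2. Step 7. Protodeboronation or oxidative homocoupling may outrun C–O bond formation at the hindered, electron-rich alkenylborate. The fallback sets out from 7 and comes back at 9. Oxidation of the C–B bond (NaBO3·4H2O, THF/H2O, rt) should give the arylacetaldehyde F3. O-Acetylation of its enol (Ac2O, Et3N, cat. DMAP, CH2Cl2) should give 9, with the E isomer expected to predominate because the di-ortho-substituted aryl group disfavours the Z form; any Z isomer is removed by chromatography.

3. Step 4. Formylation at C6, which is flanked by two benzyloxy groups, may be slow, and the acid formed may start to cleave benzyl ethers on prolonged heating. The fallback sets out from 4 and comes back at 6. Iodination at C6 (NIS, cat. TFA, MeCN/CH2Cl2, 0 °C) should give the 6-iodo-8-bromo compound F4. Iodine–magnesium exchange, selective for the C–I bond (iPrMgCl·LiCl, THF, −40 °C), followed by a DMF quench should give 6.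

**Further compounds**

F1 | step 10 | (2R,3R)-7-(benzyloxy)-2-[3,4-bis(benzyloxy)phenyl]-3-hydroxychroman-4-one (7,3',4'-tri-O-benzylfustin) | c1ccccc1COc1ccc2c(c1)O[C@H](c1ccc(OCc3ccccc3)c(OCc3ccccc3)c1)[C@@H](O)C2=O
F2 | step 10 | (2R,3S,4R)-7-(benzyloxy)-2-[3,4-bis(benzyloxy)phenyl]chromane-3,4-diol | c1ccccc1COc1ccc2c(c1)O[C@H](c1ccc(OCc3ccccc3)c(OCc3ccccc3)c1)[C@@H](O)[C@@H]2O
F3 | step 7 | 2-[(2R,3S)-3,5,7-tris(benzyloxy)-8-bromo-2-(3,4,5-tris(benzyloxy)phenyl)chroman-6-yl]acetaldehyde | c1ccccc1COc1c(CC=O)c(OCc2ccccc2)c2c(c1Br)O[C@H](c1cc(OCc3ccccc3)c(OCc3ccccc3)c(OCc3ccccc3)c1)[C@@H](OCc1ccccc1)C2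
F4 | step 4 | (2R,3S)-3,5,7-tris(benzyloxy)-8-bromo-6-iodo-2-[3,4,5-tris(benzyloxy)phenyl]chromane | c1ccccc1COc1c(I)c(OCc2ccccc2)c2c(c1Br)O[C@H](c1cc(OCc3ccccc3)c(OCc3ccccc3)c(OCc3ccccc3)c1)[C@@H](OCc1ccccc1)C2
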